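**Plan**

- Retrosynthesis: the two O–benzyl bonds are cut first (protecting groups), the C2–O bond is then traced back to a C2–B bond, and last the aryl–C1 and C2–C3 bonds are cut together.
- Enabling feature: the carbinol carbon C2 lies between the benzylic carbon C1 and the first chain carbon C3. C1–C2 can therefore be the two carbons of a vinyl boronate whose boron marks the later hydroxyl. The benzene ring is the only ring and is bought intact.
- Forward: the phenol is made into its triflate and the alkyl bromide into its Grignard reagent. One three-component coupling then joins the chain (pentadecyl onto C2, aryl onto C1), followed by boron-to-oxygen oxidation and debenzylation. No ring is formed at any stage.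
- Stereochemistry: the single center C2 is set by the chiral bisphosphine on palladium in the coupling and is carried into the alcohol with retention.

Key step: step 3

Assumption: the (Rp,Rp) enantiomer of the ligand is taken to be the one that delivers the (R)-boronate 7; the sense would be confirmed on alcohol 9 (Mosher esters), and the (Sp,Sp) enantiomer would be used with nothing else changed if it proved opposite.

**Route**

Step 1
Reactants: 1 3,5-bis(benzyloxy)phenol
Product: 2 3,5-bis(benzyloxy)phenyl trifluoromethanesulfonate
Conditions: Tf2O (1.2 equiv), pyridine (2 equiv), CH2Cl2, 0 °C to rt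
Reagents that add atoms: trifluoromethanesulfonic anhydride, O=S(=O)(OS(=O)(=O)C(F)(F)F)C(F)(F)F
Why: O-sulfonylation of a phenol with triflic anhydride and an amine base is the standard aryl triflate synthesis; the benzyl ethers are inert and the product is a stable electrophile for palladium.

Step 2
Reactants: 3 1-bromopentadecane
Product: 4 pentadecylmagnesium bromide
Conditions: Mg turnings (I2 crystal for activation), THF, slow addition at 40 °C, then 60 °C, 1 h; titrated and used as a THF solution
Reagents that add atoms: magnesium, [Mg]
Why: Grignard formation by insertion of magnesium into a primary C–Br bond; slow addition and dilution should hold back Wurtz coupling, and titration fixes the stoichiometry that clean ate complex formation needs.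

Step 3
Reactants: 5 vinylboronic acid pinacol ester (4,4,5,5-tetramethyl-2-vinyl-1,3,2-dioxaborolane); 4 pentadecylmagnesium bromide; 2 3,5-bis(benzyloxy)phenyl trifluoromethanesulfonate
Product: 7 2-[(2R)-1-[3,5-bis(benzyloxy)phenyl]heptadecan-2-yl]-4,4,5,5-tetramethyl-1,3,2-dioxaborolane, via magnesium boron ate complex 6 (not isolated)
Conditions: 5 (1.2 equiv), THF, 0 °C, then 4 (1.2 equiv), 0 °C to rt, 30 min; then NaOTf (2.4 equiv), Pd(OAc)2 (2 mol %), (Rp,Rp)-1,1'-bis[bis(4-methoxy-3,5-dimethylphenyl)phosphino]-2,2'-bis[(S)-α-(dimethylamino)benzyl]ferrocene (2.4 mol %), 2 (1.0 equiv), THF, 60 °C, 14 h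
Reagents that add atoms: none
Why: Enantioselective palladium-catalysed conjunctive cross-coupling of a vinyl boronate ate complex with an aryl triflate, a known three-component reaction that also runs with Grignard-derived complexes when NaOTf is present to support the ate complex and take up bromide. Zerovalent palladium inserts into the C–OTf bond of 2; the cationic aryl complex of divalent palladium binds the vinyl group of 6, palladium bonds to the terminal carbon C1 while the pentadecyl group shifts from boron to C2 on the face opposite the metal (1,2-metallate shift, C2–C3 bond), and reductive elimination forms the aryl–C1 bond and returns zerovalent palladium. No ring is closed. The one new stereocenter, C2, is set by the face of the vinyl group to which the chiral bisphosphine–palladium fragment binds, so the ligand enantiomer alone decides the configuration and the (R)-boronate is expected on the stated assumption; the catalyst distinguishes boron from hydrogen on the alkene and is not asked to tell the two similar arms at C2 apart. The step needs the metallate shift to win over direct transfer of the vinyl group (Suzuki–Miyaura coupling to the styrene) and over attack of free Grignard reagent on the triflate: the weakly bound triflate counterion and the wide bite angle of the ligand favour the shift, and 4 is consumed completely by 5 before 2 is added. The benzyl ethers and the saturated chain are spectators.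

Step 4
Reactants: 7 2-[(2R)-1-[3,5-bis(benzyloxy)phenyl]heptadecan-2-yl]-4,4,5,5-tetramethyl-1,3,2-dioxaborolane
Product: 9 (2R)-1-[3,5-bis(benzyloxy)phenyl]heptadecan-2-ol, via borate ester 8 (not isolated)
Conditions: 30% aq H2O2, 3 M aq NaOH, THF, 0 °C to rt
Reagents that add atoms: hydrogen peroxide, OO
Why: Alkaline peroxide oxidation of a secondary alkyl pinacol boronate: hydroperoxide adds to boron and C2 migrates from boron to oxygen with retention, so the (R) center is carried over unchanged; the benzyl ethers and the arene tolerate these conditions, and the enantiomeric purity would be checked at this stage by chiral HPLC.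

Step 5
Reactants: 9 (2R)-1-[3,5-bis(benzyloxy)phenyl]heptadecan-2-ol
Product: 10 5-[(2R)-2-hydroxyheptadecyl]benzene-1,3-diol
Conditions: H2 (1 atm), 10% Pd/C, EtOAc/EtOH, rt
Reagents that add atoms: none
Why: Hydrogenolysis of aryl benzyl ethers over palladium on carbon; the C2 hydroxyl is homobenzylic and not benzylic, so its C–O bond and the stereocenter should stay untouched.

**Compound list**

1 | 3,5-bis(benzyloxy)phenol | Oc1cc(OCc2ccccc2)cc(OCc2ccccc2)c1 | starting material
2 | 3,5-bis(benzyloxy)phenyl trifluoromethanesulfonate | O=S(=O)(Oc1cc(OCc2ccccc2)cc(OCc2ccccc2)c1)C(F)(F)F | intermediate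
3 | 1-bromopentadecane | CCCCCCCCCCCCCCCBr | starting material
4 | pentadecylmagnesium bromide | CCCCCCCCCCCCCCC[Mg]Br | intermediate
5 | vinylboronic acid pinacol ester (4,4,5,5-tetramethyl-2-vinyl-1,3,2-dioxaborolane) | C=CB1OC(C)(C)C(C)(C)O1 | starting material
6 | bromomagnesium 4,4,5,5-tetramethyl-2-pentadecyl-2-vinyl-1,3,2-dioxaborolan-2-uide (ate complex) | CCCCCCCCCCCCCCC[B-]1(C=C)OC(C)(C)C(C)(C)O1.[Mg+]Br | intermediate
7 | 2-[(2R)-1-[3,5-bis(benzyloxy)phenyl]heptadecan-2-yl]-4,4,5,5-tetramethyl-1,3,2-dioxaborolane | CCCCCCCCCCCCCCC[C@@H](B1OC(C)(C)C(C)(C)O1)Cc1cc(OCc2ccccc2)cc(OCc2ccccc2)c1 | intermediate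
8 | 2-{[(2R)-1-[3,5-bis(benzyloxy)phenyl]heptadecan-2-yl]oxy}-4,4,5,5-tetramethyl-1,3,2-dioxaborolane (borate ester) | CCCCCCCCCCCCCCC[C@@H](OB1OC(C)(C)C(C)(C)O1)Cc1cc(OCc2ccccc2)cc(OCc2ccccc2)c1 | intermediate
9 | (2R)-1-[3,5-bis(benzyloxy)phenyl]heptadecan-2-ol | CCCCCCCCCCCCCCC[C@@H](O)Cc1cc(OCc2ccccc2)cc(OCc2ccccc2)c1 | intermediate
10 | 5-[(2R)-2-hydroxyheptadecyl]benzene-1,3-diol | CCCCCCCCCCCCCCC[C@@H](O)Cc1cc(O)cc(O)c1 | target

**Step count**

Total: 5 steps. Longest linear sequence: 4 steps (steps 1, 3, 4, 5 from 1; equally steps 2, 3, 4, 5 from 3).

**Steps most likely to fail**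

Step 3. The metallate shift may lose to direct transfer of the vinyl group, bromide may slow the catalyst, or the facial selectivity may fall short with the long alkyl migrating group. The fallback sets out from triflate 2 and comes back at boronate 7, and it moves the stereo-determining event from the coupling to an alkene diboration. Commercial 1-heptadecene would be diborated enantioselectively with bis(pinacolato)diboron under Pt(dba)3 and a TADDOL-derived phenylphosphonite ligand (THF, 60 °C), the ligand enantiomer being chosen for the (S) product, to give (S)-2,2'-(heptadecane-1,2-diyl)bis(4,4,5,5-tetramethyl-1,3,2-dioxaborolane) F1. Suzuki–Miyaura coupling of F1 with 2 (Pd(OAc)2, RuPhos (2-dicyclohexylphosphino-2',6'-diisopropoxybiphenyl), KOH, THF/H2O, 70 °C) should take place only at the primary C–B bond, which the neighbouring boronate activates, and should leave the secondary boronate in place, which is 7.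

Step 2. Wurtz homocoupling during magnesium insertion and an uncertain titre may carry free Grignard reagent or unreacted 5 into the coupling. The fallback sets out from bromide 3 and comes back at ate complex 6, and it avoids the long-chain Grignard reagent altogether. Copper-catalysed borylation of 3 with bis(pinacolato)diboron (CuI, PPh3, LiOMe, DMF, rt) would give 4,4,5,5-tetramethyl-2-pentadecyl-1,3,2-dioxaborolane F2, which can be purified and weighed. Addition of commercial vinylmagnesium bromide (THF, 0 °C to rt) to F2 should then give the same ate complex 6, which enters step 3 unchanged.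

Step 5. The hydrogenolysis may stall at the mono-benzyl ether through catalyst poisoning by traces of phosphine or boron residues or through the waxy substrate coating the catalyst. The fallback sets out from alcohol 9 and comes back at target 10, and it replaces reductive cleavage by Lewis-acid dealkylation: BCl3 with pentamethylbenzene as benzyl cation scavenger in CH2Cl2 at −78 °C, then methanol quench, should remove both aryl benzyl ethers without ionising the non-benzylic secondary alcohol. This fallback makes no new compound.

**Further compounds**

F1 | step 3 | (S)-2,2'-(heptadecane-1,2-diyl)bis(4,4,5,5-tetramethyl-1,3,2-dioxaborolane) | CCCCCCCCCCCCCCC[C@@H](B1OC(C)(C)C(C)(C)O1)CB1OC(C)(C)C(C)(C)O1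
F2 | step 2 | 4,4,5,5-tetramethyl-2-pentadecyl-1,3,2-dioxaborolane | CCCCCCCCCCCCCCCB1OC(C)(C)C(C)(C)O1
F0 | step 5 | none | none
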